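The overall equation cannot be the whole story: the Sub consumed in Saturday's run by its last reading comes to 0.485 M, more than the Rgt charge of 0.400 M, so some Sub must go without Rgt.

| setting | Saturday's | Monday's | Thursday's | Sunday's | Friday's |
|---|---|---|---|---|---|
| Sub | 0.500 M | 0.250 M | 1.50 M | 0.500 M | 0.500 M |
| Rgt | 0.400 M | 0.150 M | 0.400 M | 0.200 M | 0.110 M |
| time |  |  |  |  | 100 min |

| run | time / min | [Sub] / M |
|---|---|---|
| Saturday's run | 4.0 | 0.4039 |
| Saturday's run | 6.3 | 0.3614 |
| Saturday's run | 10 | 0.3090 |
| Saturday's run | 16 | 0.2355 |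
| Saturday's run | 25 | 0.1660 |
| Saturday's run | 40 | 0.0981 |
| Saturday's run | 63 | 0.0450 |
| Saturday's run | 100 | 0.0149 |
| Monday's run | 4.0 | 0.2211 |
| Monday's run | 6.3 | 0.2074 |
| Monday's run | 10 | 0.1838 |
| Monday's run | 16 | 0.1568 |
| Monday's run | 25 | 0.1232 |
| Monday's run | 40 | 0.0823 |
| Monday's run | 63 | 0.0469 |
| Monday's run | 100 | 0.0190 |
| Thursday's run | 4.0 | 1.1166 |
| Thursday's run | 6.3 | 0.9751 |
| Thursday's run | 10 | 0.7942 |
| Thursday's run | 16 | 0.5975 |
| Thursday's run | 25 | 0.4237 |
| Thursday's run | 40 | 0.2650 |
| Thursday's run | 63 | 0.1438 |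
| Thursday's run | 100 | 0.0599 |
| Sunday's run | 4.0 | 0.4262 |
| Sunday's run | 6.3 | 0.3897 |
| Sunday's run | 10 | 0.3378 |
| Sunday's run | 16 | 0.2810 |
| Sunday's run | 25 | 0.2082 |
| Sunday's run | 40 | 0.1381 |
| Sunday's run | 63 | 0.0783 |
| Sunday's run | 100 | 0.0332 |

(standard deviation of a reading: 0.002 M)

- Overall: Sub + Rgt -> Prd.
- Constant volume, constant temperature.
- "The second partner" is Rgt.
- An order is taken over about fifteen percent of the charge, up and down.

* the power of [Rgt] that the first rate follows, about the charge of the Saturday's run; measure it at two percent of Sub made into Prd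
* the power of [Sub] that the first rate follows, about the charge of the Saturday's run; measure it at two percent of Sub made into Prd (one fixed amount of Prd, the same in the runs compared)
* Sub in the Friday's run at 100 min, as a share of the Sub charged

So we want to know how much of the loss of Sub goes with Rgt. If a path removes a steady fraction of Sub each minute, as in a pseudo-first-order loss, the logarithm of [Sub] at the start over [Sub] now grows steadily, and the contributions of several such paths simply add. We call this logarithm the log-drop. By 100 min it is 3.51 on Saturday and 2.71 on Sunday, and these two runs share their Sub charge but differ in Rgt. Their difference divided by the difference in charge gives 4.01 M⁻¹, the log-drop gained per molar of Rgt charged, and this is the number we freeze.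

Friday's run has Sunday's Sub charge but 0.110 M of Rgt, so we take its log-drop as 2.35, which leaves 9.52% of its Sub. For the powers we take the equation at its word for Prd: if each Prd takes one Sub and one Rgt in a single act, the rate of making it goes near the first power of each, whatever else consumes Sub.

The forecast differs from us on the powers, giving 0.57 for Rgt and 1.3 for Sub, on the ground that “the Rgt path carries about 58% of the rate”; separately it puts Friday at 8.1%, from a log-drop of about 2.5 got by interpolating between runs.

The flask gives 1.1 for Rgt, 1.1 for Sub and 8.51% for Friday's run. Sunday's rate of making Prd stands at 0.46 of Saturday's, from 0.500 of its Rgt charge.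

    Sub + Rgt → Prd (0.04014 M⁻¹ min⁻¹)
    Sub + Rgt → Sid (0.02226 M⁻¹ min⁻¹)
    2 Sub → X (0.01362 M⁻¹ min⁻¹)
    Sub → G (0.01662 min⁻¹)

Friday's log-drop comes to 2.46, which is 0.250 below Sunday's, where 4.01 M⁻¹ had said 0.361. On Monday's run the same 4.01 M⁻¹ assigns 0.601 of a log-drop of 2.58 to Rgt, a quarter.

The runs are simulated from invented constants.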